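## The problem

The target 31 is a tetracycle in which a 5,7-dihydroxy-6,8-diformylchroman (rings A and B), a nine-membered carbocycle (ring C) and a gem-dimethylcyclobutane (ring D) are fused in a row. The terpenoid part is numbered as a caryophyllane: C1–C9 form ring C, C1/C9/C10/C11 form ring D, C4 is the quaternary carbon bearing the ring oxygen and a methyl group, C5 is the neighbouring methine, and C1′ is the benzylic carbon carrying phenyl. Both ring fusions are trans: the C4 methyl group and H5 are anti, and H1 and H9 are anti. Three of the five stereocentres (C1′, C5, C4) are contiguous on the dihydropyran ring, so C1′ can direct C5 and C5 can direct C4. C1 and C9 lie across ring C, two methylene groups away from C4; C1 can be reached only through the conformation of the nine-membered ring and C9 through equilibration next to a carbonyl group. The nine-membered ring is the entropic and enthalpic obstacle, and it has to be closed between two chains that sit trans on a six-membered ring. The groups that will not survive rough treatment are the exocyclic 1,1-disubstituted alkene next to the strained cyclobutane (acids open the way to cyclobutylcarbinyl cation rearrangements), the ionisable tertiary alkyl aryl ether at C4, and the two aldehydes flanked by free phenols. The enabling feature is that C8, the carbon that carries the exocyclic methylene group, is bonded directly to the cyclobutane methine C9. A C8 ketone conjugated with a C9=C1 double bond is therefore a (Z)-cyclonon-2-enone whose alkene is the bond shared by rings C and D: ring C can be closed by alkene metathesis at C9=C1, and the enone then accepts C11 at C1 and C10 at C9.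

## Retrosynthesis

**31 ⇒ 29.** The two aryl–CHO bonds are cut first. Aldehydes ortho to free phenols would not survive the ylides, hydrides and Lewis acids used earlier, and the free 5,7-dihydroxy ring of 29 has exactly two open positions. The neighbouring option, formylating a dimethyl ether and demethylating afterwards, would expose the alkene, the cyclobutane and the C4 ether to a chelating boron or titanium halide. The forward reaction must formylate twice in one operation without touching the 1,1-disubstituted alkene.

**29 ⇒ 28 ⇒ 27.** The exocyclic C8=CH2 bond is cut to ketone 28, and the two phenols are traced to the methyl ethers of 27. The ethers are cleaved while C8 is still a ketone, so that no alkene is present when BBr3 is used. This asks BBr3 to spare the C4–O bond, and the Wittig reaction to work on a hindered ketone in the presence of two phenoxides.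

**27 ⇒ 24 ⇒ 22 ⇒ 19 + 21.** Cutting C9–C10 and then C1–C11 removes ring D altogether. The two bonds map onto the α- and β-carbons of enone 19, and the four-carbon unit is the ketene silyl acetal 21, made from methyl isobutyrate 20. A one-step photocycloaddition with isobutylene would be shorter, but medium-ring enones tend to dissipate excitation by Z/E isomerisation; it is kept as a fallback. The Michael adduct is deliberately carried as its silyl enol ether 22, through alcohol 23 to tosylate 24. Deprotonation of the free ketone would favour the less hindered C7, and a C7 enolate would close a six-membered ring instead of the cyclobutane. The forward sequence needs the correct face at C1, a 4-exo-tet closure at a neopentyl carbon, and equilibration of C9 to the trans fusion.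

**19 ⇒ 18.** The C9=C1 bond is cut by retro-metathesis, which removes ring C and leaves chroman 18 with a but-3-enyl chain on C4 and a 3-oxopent-4-enyl chain on C5. Cutting C8–C9 instead (chromium-mediated addition of a vinyl iodide to an aldehyde) would be one operation shorter but needs a stereodefined iodoalkene, excess chromium salt and a final oxidation. The metathesis cut is catalytic, delivers the enone at the right oxidation level, and lets ring size fix the Z geometry. The forward reaction must favour cyclisation over dimerisation.

**18 ⇒ 14 ⇒ 10.** Functional-group changes only. The vinyl ketone comes from the silyl ether of 14 (desilylation, oxidation, vinyl addition, oxidation). The but-3-enyl group comes from the allyl group of 10 by one-carbon homologation (hydroboration, oxidation, methylenation). The allyl group is accepted, despite the three extra steps, because of the stereochemical argument in the next paragraph.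

**10 ⇒ 8 ⇒ 7.** The C4–C3 bond (chroman C2–allyl) and the C4–CH3 bond are cut, so the lactone carbonyl carbon of 7 becomes the quaternary ether carbon. In the oxocarbenium ion the C5 chain and the phenyl group should be trans-diaxial, and the last nucleophile should enter anti to the adjacent C5 chain. The target has the C3 chain, not the methyl group, anti to the C5 chain, so methyl is put in first (hemiketal 8) and the carbon chain last, as allylsilane. The reverse order (butenyl first, methyl last) is three steps shorter but is predicted to give the C4 epimer; it is the fallback if the prediction is wrong.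

**7 ⇒ 3 + 5.** The C5–C6 bond is cut to the enolate of lactone 3 and iodide 5 (from 3-iodopropan-1-ol 4). Alkylation anti to the phenyl group gives the trans relationship. A bulky silyl ether is chosen because its oxygen is a poor neighbouring group towards the later oxocarbenium ion.

**3 ⇒ 1 + 2.** The C1′–phenyl bond is cut to 5,7-dimethoxycoumarin 1 and phenylboronic acid 2. This is the only reagent-controlled stereocentre; every other centre is relayed from it.

## Roads not taken

**Alternative 1: Wolff contraction of a cyclopentanone.** Here the cyclobutane is not annulated but contracted: the C9–C10 bond arises when C10 migrates to the carbene carbon of diazoketone A1, and C8 is extruded as the ester carbon of A2. Irradiation in methanol followed by NaOMe should give the trans cyclobutane ester reliably. Its real merit is that C1 would be set on a five-membered ring, where reagent-controlled conjugate additions are dependable, and that no neopentyl 4-exo-tet alkylation is needed. In both respects it is better than the chosen plan. Its weakness is that ring C is still open in A2 and must be closed between C7 and the ester carbon C8, an sp3–acyl bond for which no method comparable to metathesis exists at this ring size. The five-membered fragment also has to be attached to the chroman as a complex alkyl nucleophile at the quaternary C4, and the diazo group needs activation steps. Against its stereochemical certainty the chosen plan sets a precedented ring closure and a cyclobutane built from two simple reagents on the closed ring.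

**Alternative 2: anionic oxy-Cope ring expansion.** The cut is C5–C6: alkoxide formation from the cyclobutane-fused cyclopentanol A3 with KH and 18-crown-6 should trigger a [3,3] shift through a boat transition state and expand the five-membered ring to the nine-membered enone A4. Ring C is formed without high dilution, ring D is present from the start, and chirality transfer fixes C5 relative to C1; this relay is better than relying on medium-ring face selectivity. The price is paid elsewhere. The chroman is not yet closed in A4, so the C4–O bond and the C4 stereocentre must come from adding the phenol across the C3=C4 alkene of a caryophyllene-like ring, which requires cationic activation of a medium ring prone to transannular reactions, and nothing secures the facial outcome. A3 itself needs the vinyl and the bulky alkenyl group cis on a bicyclo[3.2.0]heptane with a defined alkene geometry, and the benzylic centre must be set on an open chain. The chosen plan fixes C1′, C5 and C4 early on a rigid lactone and avoids late cation chemistry, but it gives up the built-in C1/C5 relay.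

**Alternative 3: Ramberg–Bäcklund contraction.** The cut is a C2=C3 alkene: the ten-membered sulfone A5 is halogenated next to sulfur with KOH on alumina and CBr2F2, and the episulfone loses SO2 to give the nine-membered (Z)-cycloalkene A6. A ten-membered thiacycle closes more easily than a nine-membered carbocycle, and an enantiopure cyclobutane fragment would bring C1 and C9 in fixed, so this road is the safest stereochemically and better than the chosen plan on that count. It is weaker in three ways. One C–S bond must be made at C3, a neopentyl-type carbon attached to the quaternary C4, where substitution is slow. The cyclobutane fragment with its C8 ketal needs its own multistep enantioselective synthesis and a further coupling to the chroman. The C2=C3 alkene is superfluous and costs a hydrogenation before the C8 methylene can be installed. The chosen plan is shorter and uses its enone constructively, at the cost of an unproven facial selectivity at C1.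

Key step: step 13

Assumption: addition of 21 to enone 19 is taken to occur on the face of C1 that gives the 1S configuration drawn for 22; this rests on the conformation of the nine-membered ring and not on a neighbouring stereocentre.

Assumption: the trans-fused four/nine-ring ketone 27 is taken to be more stable than its C9 epimer 26, as is general for bicyclo[7.2.0]undecanones of the caryophyllane type.

## Route

Step 1
Reactants: 1 5,7-dimethoxycoumarin; 2 phenylboronic acid
Product: 3 (4S)-5,7-dimethoxy-4-phenylchroman-2-one
Conditions: Rh(acac)(C2H4)2 (3 mol%), (S)-SEGPHOS, dioxane/H2O, 60 °C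
Reagents that add atoms: none
Why: Rhodium-catalysed asymmetric 1,4-addition of an arylboronic acid to a coumarin (Hayashi–Miyaura type): aryl-rhodium insertion into C3=C4, then hydrolysis. The bisphosphine controls the face; the ligand enantiomer is the one that gives the 4S lactone [(S)-SEGPHOS by analogy with simple coumarins].

Step 2
Reactants: 4 3-iodopropan-1-ol
Product: 5 tert-butyl(3-iodopropoxy)diphenylsilane
Conditions: t-BuPh2SiCl, imidazole, CH2Cl2, 0 °C → rt
Reagents that add atoms: tert-butylchlorodiphenylsilane, CC(C)(C)[Si](Cl)(c1ccccc1)c1ccccc1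
Why: Imidazole-assisted O-silylation of a primary alcohol. The bulky, weakly basic silyl ether withstands BF3·OEt2 and is a poor neighbouring group towards the oxocarbenium ion of step 5.

Step 3
Reactants: 3 (4S)-5,7-dimethoxy-4-phenylchroman-2-one; 5 tert-butyl(3-iodopropoxy)diphenylsilane
Product: 7 (3R,4S)-3-[3-(tert-butyldiphenylsilyloxy)propyl]-5,7-dimethoxy-4-phenylchroman-2-one, via lithium lactone enolate 6 (not isolated)
Conditions: LiN(SiMe3)2, THF, −78 °C; then 5, DMPU, −78 → −30 °C
Reagents that add atoms: none
Why: Lactone enolate alkylation. The 4-phenyl group sits pseudoaxial next to the peri methoxy group and shields one face, so the primary iodide enters anti to it and C3 is set trans to C4 (3R).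

Step 4
Reactants: 7 (3R,4S)-3-[3-(tert-butyldiphenylsilyloxy)propyl]-5,7-dimethoxy-4-phenylchroman-2-one
Product: 8 (3R,4S)-3-[3-(tert-butyldiphenylsilyloxy)propyl]-5,7-dimethoxy-2-methyl-4-phenylchroman-2-ol (hemiketal, both C2 epimers, in equilibrium with the ring-opened hydroxy ketone)
Conditions: CH3Li (1.1 equiv), THF, −78 °C; AcOH quench at −78 °C
Reagents that add atoms: methyllithium, [Li]C
Why: Single addition of an organolithium to a lactone: the tetrahedral lithium alkoxide persists at −78 °C, and the cold acidic quench avoids epimerisation at C3. C2 is not a permanent stereocentre at this stage.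

Step 5
Reactants: 8 hemiketal
Product: 10 (2S,3R,4S)-2-allyl-3-[3-(tert-butyldiphenylsilyloxy)propyl]-5,7-dimethoxy-2-methyl-4-phenylchroman, via 3,4-dihydrochromenylium ion 9 (not isolated)
Conditions: CH2=CHCH2SiMe3 (4 equiv), BF3·OEt2 (2 equiv), CH2Cl2, −78 → −40 °C
Reagents that add atoms: allyltrimethylsilane, C=CC[Si](C)(C)C
Why: Hosomi–Sakurai allylation of a cyclic hemiketal through oxocarbenium ion 9. In the preferred half-chair the C3 chain and the 4-phenyl group are trans-diaxial, and the allylsilane attacks C2 axially, anti to the adjacent C3 chain. Allyl therefore ends trans to that chain and cis to phenyl, with methyl cis to the chain (2S).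

Step 6
Reactants: 10 (2S,3R,4S)-2-allyl chroman
Product: 12 3-[(2S,3R,4S)-3-[3-(tert-butyldiphenylsilyloxy)propyl]-5,7-dimethoxy-2-methyl-4-phenylchroman-2-yl]propan-1-ol, via B-alkyl-9-borabicyclo[3.3.1]nonane 11 (not isolated)
Conditions: 9-BBN, THF, 0 °C → rt; then NaOH, H2O2, 0 °C
Reagents that add atoms: hydrogen peroxide, OO; 9-borabicyclo[3.3.1]nonane (boron of intermediate 11 only), B1C2CCCC1CCC2
Why: Anti-Markovnikov hydroboration of the only alkene, then oxidation of borane 11 with retention. Silyl and aryl ethers are inert.

Step 7
Reactants: 12 primary alcohol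
Product: 13 3-[(2S,3R,4S)-3-[3-(tert-butyldiphenylsilyloxy)propyl]-5,7-dimethoxy-2-methyl-4-phenylchroman-2-yl]propanal
Conditions: Dess–Martin periodinane, NaHCO3, CH2Cl2, 0 °C → rt
Reagents that add atoms: none
Why: Dess–Martin oxidation of a primary alcohol to the aldehyde under buffered conditions; no α-stereocentre is at risk.

Step 8
Reactants: 13 aldehyde
Product: 14 (2S,3R,4S)-2-(but-3-enyl)-3-[3-(tert-butyldiphenylsilyloxy)propyl]-5,7-dimethoxy-2-methyl-4-phenylchroman
Conditions: Ph3PCH3Br, KOt-Bu, THF, 0 °C → rt
Reagents that add atoms: methyltriphenylphosphonium bromide, C[P+](c1ccccc1)(c1ccccc1)c1ccccc1.[Br-]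
Why: Wittig methylenation of an unhindered aldehyde completes the one-carbon homologation of allyl to but-3-enyl.

Step 9
Reactants: 14 silyl ether
Product: 15 3-[(2S,3R,4S)-2-(but-3-enyl)-5,7-dimethoxy-2-methyl-4-phenylchroman-3-yl]propan-1-ol
Conditions: Bu4NF, THF, rt; aq. NH4Cl
Reagents that add atoms: none
Why: Fluoride cleavage of a primary silyl ether; nothing else in 14 is sensitive to fluoride or mild base.

Step 10
Reactants: 15 primary alcohol
Product: 16 3-[(2S,3R,4S)-2-(but-3-enyl)-5,7-dimethoxy-2-methyl-4-phenylchroman-3-yl]propanal
Conditions: Dess–Martin periodinane, NaHCO3, CH2Cl2, 0 °C → rt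
Reagents that add atoms: none
Why: Dess–Martin oxidation; the terminal alkene and the electron-rich arene are untouched.

Step 11
Reactants: 16 aldehyde
Product: 17 5-[(2S,3R,4S)-2-(but-3-enyl)-5,7-dimethoxy-2-methyl-4-phenylchroman-3-yl]pent-1-en-3-ol (both carbinol epimers)
Conditions: CH2=CHMgBr, THF, −78 °C; aq. NH4Cl
Reagents that add atoms: vinylmagnesium bromide, C=C[Mg]Br
Why: 1,2-Addition of a vinyl Grignard reagent to an aldehyde. The carbinol centre forms unselectively and is removed in step 12.

Step 12
Reactants: 17 allylic alcohol
Product: 18 5-[(2S,3R,4S)-2-(but-3-enyl)-5,7-dimethoxy-2-methyl-4-phenylchroman-3-yl]pent-1-en-3-one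
Conditions: Dess–Martin periodinane, NaHCO3, CH2Cl2, 0 °C
Reagents that add atoms: none
Why: Dess–Martin oxidation of an allylic alcohol to the vinyl ketone under neutral conditions. The enone is prone to polymerisation and conjugate addition and is used at once.

Step 13
Reactants: 18 vinyl ketone with the but-3-enyl chain on C4
Product: 19 chroman-fused (Z)-cyclonon-2-enone (4S,5R,1′S; C8 ketone, C9=C1 alkene, ring C trans-fused to the 5,7-dimethoxy-4-phenylchroman)
Conditions: second-generation Grubbs catalyst RuCl2(=CHPh)(PCy3)(H2IMes) (10 mol%, in portions), 1,4-benzoquinone (20 mol%), toluene, 0.001 M, 80 °C, argon sparge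
Reagents that add atoms: none
Why: Ring-closing alkene metathesis to a medium-ring 2-enone; the closest known cases are eight- and nine-membered cycloalkenones closed on conformationally biased substrates. The ruthenium benzylidene initiates at the electron-neutral but-3-enyl alkene, the alkylidene at C1 adds across the vinyl ketone, and cycloreversion of the ruthenacyclobutane gives the C9=C1 bond and a ruthenium methylidene while ethylene leaves the solution. Ring C is closed end to end between the two terminal alkene carbons, and the alkene becomes endocyclic. No stereocentre is formed; the alkene must be Z, which the ring size enforces. The step needs cyclisation to win over cross-metathesis to dimers and oligomers. High dilution, the quaternary C4 carrying one chain, and the half-chair in which both chains are pseudoequatorial and gauche (the arrangement the finished skeleton itself requires) provide that bias. The terminal alkene must not migrate before closure; benzoquinone intercepts the ruthenium hydrides responsible.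

Step 14
Reactants: 20 methyl isobutyrate
Product: 21 tert-butyl[(1-methoxy-2-methylprop-1-enyl)oxy]dimethylsilane
Conditions: LiN(i-Pr)2, THF, −78 °C; then t-BuMe2SiCl, DMPU, −78 °C → rt
Reagents that add atoms: tert-butylchlorodimethylsilane, CC(C)(C)[Si](C)(C)Cl
Why: Kinetic ester enolate formation and O-silylation give the tetrasubstituted ketene silyl acetal; no geometrical isomers arise because the two carbon substituents are identical.

Step 15
Reactants: 19 chroman-fused (Z)-cyclonon-2-enone; 21 ketene silyl acetal
Product: 22 C8 tert-butyldimethylsilyl enol ether (C8=C9, ring-cis) carrying the C(CH3)2CO2CH3 group on C1 (1S,4S,5R,1′S)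
Conditions: HN(SO2CF3)2 (5 mol%), CH2Cl2, −78 °C; then Et3N
Reagents that add atoms: none
Why: Mukaiyama–Michael addition catalysed by a silyl triflimide formed in situ: the silylated enone is attacked at C1 and the silyl group ends on the C8 oxygen, so the enol ether is regiodefined at C8=C9. The C1 centre results from attack on the ring face assumed above.

Step 16
Reactants: 22 silyl enol ether ester
Product: 23 neopentyl alcohol (CO2CH3 of 22 reduced to CH2OH; silyl enol ether retained)
Conditions: i-Bu2AlH, CH2Cl2, −78 → 0 °C; aq. KNaC4H4O6
Reagents that add atoms: none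
Why: Hydride reduction of a hindered ester to the primary alcohol; silyl enol ethers are inert to i-Bu2AlH and survive a buffered tartrate work-up.

Step 17
Reactants: 23 neopentyl alcohol
Product: 24 neopentyl p-toluenesulfonate (silyl enol ether retained)
Conditions: TsCl, Et3N, DMAP (cat.), CH2Cl2, 0 °C → rt
Reagents that add atoms: p-toluenesulfonyl chloride, Cc1ccc(cc1)S(=O)(=O)Cl
Why: Sulfonylation at oxygen is not hampered by the neopentyl environment, and the amine base keeps the acid-labile enol ether intact.

Step 18
Reactants: 24 neopentyl p-toluenesulfonate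
Product: 27 trans-fused cyclobutane ketone (1S,4S,5R,9R,1′S; 5,7-dimethoxy; C8 ketone), via tris(dimethylamino)sulfonium enolate 25 (not isolated), via cis-fused C9-epimeric ketone 26 (not isolated)
Conditions: [(Me2N)3S][Me3SiF2], THF, 0.002 M, 0 → 40 °C; then KOt-Bu (cat.), t-BuOH, rt
Reagents that add atoms: none
Why: Fluoride-triggered regiospecific enolate alkylation: desilylation gives the C9 enolate 25, which closes the cyclobutane by 4-exo-tet displacement of the sulfonate, helped by the gem-dimethyl group. High dilution keeps intermolecular proton transfer (which would pass the enolate to C7 and a six-membered ring) slower than closure, and O-alkylation would need an E enolate within the nine-membered ring. KOt-Bu then equilibrates any cis-fused ketone 26 through the C9 enolate to the trans-fused ketone 27.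

Step 19
Reactants: 27 trans-fused dimethoxy ketone
Product: 28 trans-fused 5,7-dihydroxy ketone (1S,4S,5R,9R,1′S)
Conditions: BBr3, CH2Cl2, −78 → 0 °C; then H2O
Reagents that add atoms: none
Why: Lewis acid cleavage of both aryl methyl ethers (boron coordination, bromide attack at methyl) at a stage with no alkene present. The chroman oxygen, flanked by the quaternary C4, should coordinate boron less readily than the methoxy oxygens.

Step 20
Reactants: 28 dihydroxy ketone
Product: 29 5,7-dihydroxy compound with the exocyclic C8 methylene group (1S,4S,5R,9R,1′S)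
Conditions: Ph3PCH3Br, KOt-Bu (excess), toluene/THF, 70 °C
Reagents that add atoms: methyltriphenylphosphonium bromide, C[P+](c1ccccc1)(c1ccccc1)c1ccccc1.[Br-]
Why: Wittig methylenation of the hindered C8 ketone with excess ylide, the phenols being carried as phenoxides. The basic medium can only reinforce the trans fusion at C9.

Step 21
Reactants: 29 dihydroxy alkene
Product: 31 target, 6,8-diformyl-5,7-dihydroxy compound (1S,4S,5R,9R,1′S), via bis(dimethyliminium) dichloride 30 (not isolated)
Conditions: POCl3, DMF, EtOAc, 0 °C → rt; then aq. NaOAc
Reagents that add atoms: N,N-dimethylformamide, CN(C)C=O; water, O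
Why: Double Vilsmeier–Haack formylation of a phloroglucinol-type ring at its only two free positions; hydrolysis of the bis(iminium) salt 30 gives the dialdehyde. The weakly acidic medium should leave the 1,1-disubstituted alkene and the cyclobutane alone.

## Compound list

1 | 5,7-dimethoxycoumarin | COc1cc(OC)c2ccc(=O)oc2c1 | starting material
2 | phenylboronic acid | OB(O)c1ccccc1 | starting material
3 | (4S)-5,7-dimethoxy-4-phenylchroman-2-one | O=C1C[C@@H](c2ccccc2)c2c(OC)cc(OC)cc2O1 | intermediate
4 | 3-iodopropan-1-ol | OCCCI | starting material
5 | tert-butyl(3-iodopropoxy)diphenylsilane | CC(C)(C)[Si](c1ccccc1)(c1ccccc1)OCCCI | intermediate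
6 | lithium enolate of lactone 3 | [Li]OC1=C[C@@H](c2ccccc2)c2c(OC)cc(OC)cc2O1 | intermediate (not isolated)
7 | (3R,4S)-3-[3-(tert-butyldiphenylsilyloxy)propyl]-5,7-dimethoxy-4-phenylchroman-2-one (3,4-trans) | CC(C)(C)[Si](c1ccccc1)(c1ccccc1)OCCC[C@@H]1[C@@H](c2ccccc2)c2c(OC)cc(OC)cc2OC1=O | intermediate
8 | (3R,4S)-3-[3-(tert-butyldiphenylsilyloxy)propyl]-5,7-dimethoxy-2-methyl-4-phenylchroman-2-ol (hemiketal, C2 epimers) | CC(C)(C)[Si](c1ccccc1)(c1ccccc1)OCCC[C@@H]1[C@@H](c2ccccc2)c2c(OC)cc(OC)cc2OC1(C)O | intermediate
9 | (3R,4S)-3-[3-(tert-butyldiphenylsilyloxy)propyl]-5,7-dimethoxy-2-methyl-4-phenyl-3,4-dihydrochromenylium hydroxytrifluoroborate | CC(C)(C)[Si](c1ccccc1)(c1ccccc1)OCCC[C@@H]1[C@@H](c2ccccc2)c2c(OC)cc(OC)cc2[O+]=C1C.O[B-](F)(F)F | intermediate (not isolated)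
10 | (2S,3R,4S)-2-allyl-3-[3-(tert-butyldiphenylsilyloxy)propyl]-5,7-dimethoxy-2-methyl-4-phenylchroman (allyl trans to the C3 chain) | CC(C)(C)[Si](c1ccccc1)(c1ccccc1)OCCC[C@@H]2[C@@H](c3ccccc3)c3c(OC)cc(OC)cc3O[C@@]2(C)CC=C | intermediate
11 | B-alkyl-9-borabicyclo[3.3.1]nonane from 10 (boron on the terminal carbon of the former allyl group) | CC(C)(C)[Si](c1ccccc1)(c1ccccc1)OCCC[C@@H]2[C@@H](c3ccccc3)c3c(OC)cc(OC)cc3O[C@@]2(C)CCCB1C2CCCC1CCC2 | intermediate (not isolated)
12 | 3-[(2S,3R,4S)-3-[3-(tert-butyldiphenylsilyloxy)propyl]-5,7-dimethoxy-2-methyl-4-phenylchroman-2-yl]propan-1-ol | CC(C)(C)[Si](c1ccccc1)(c1ccccc1)OCCC[C@@H]2[C@@H](c3ccccc3)c3c(OC)cc(OC)cc3O[C@@]2(C)CCCO | intermediate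
13 | 3-[(2S,3R,4S)-3-[3-(tert-butyldiphenylsilyloxy)propyl]-5,7-dimethoxy-2-methyl-4-phenylchroman-2-yl]propanal | CC(C)(C)[Si](c1ccccc1)(c1ccccc1)OCCC[C@@H]2[C@@H](c3ccccc3)c3c(OC)cc(OC)cc3O[C@@]2(C)CCC=O | intermediate
14 | (2S,3R,4S)-2-(but-3-enyl)-3-[3-(tert-butyldiphenylsilyloxy)propyl]-5,7-dimethoxy-2-methyl-4-phenylchroman | CC(C)(C)[Si](c1ccccc1)(c1ccccc1)OCCC[C@@H]2[C@@H](c3ccccc3)c3c(OC)cc(OC)cc3O[C@@]2(C)CCC=C | intermediate
15 | 3-[(2S,3R,4S)-2-(but-3-enyl)-5,7-dimethoxy-2-methyl-4-phenylchroman-3-yl]propan-1-ol | OCCC[C@@H]2[C@@H](c3ccccc3)c3c(OC)cc(OC)cc3O[C@@]2(C)CCC=C | intermediate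
16 | 3-[(2S,3R,4S)-2-(but-3-enyl)-5,7-dimethoxy-2-methyl-4-phenylchroman-3-yl]propanal | O=CCC[C@@H]2[C@@H](c3ccccc3)c3c(OC)cc(OC)cc3O[C@@]2(C)CCC=C | intermediate
17 | 5-[(2S,3R,4S)-2-(but-3-enyl)-5,7-dimethoxy-2-methyl-4-phenylchroman-3-yl]pent-1-en-3-ol (carbinol epimers) | C=CC(O)CC[C@@H]2[C@@H](c3ccccc3)c3c(OC)cc(OC)cc3O[C@@]2(C)CCC=C | intermediate
18 | 5-[(2S,3R,4S)-2-(but-3-enyl)-5,7-dimethoxy-2-methyl-4-phenylchroman-3-yl]pent-1-en-3-one | C=CC(=O)CC[C@@H]2[C@@H](c3ccccc3)c3c(OC)cc(OC)cc3O[C@@]2(C)CCC=C | intermediate
19 | chroman-fused (Z)-cyclonon-2-enone (4S,5R,1′S; C8 ketone, C9=C1) | C1/C=C\C(=O)CC[C@@H]2[C@@H](c3ccccc3)c3c(OC)cc(OC)cc3O[C@@]2(C)C1 | intermediate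
20 | methyl isobutyrate | COC(=O)C(C)C | starting material
21 | tert-butyl[(1-methoxy-2-methylprop-1-enyl)oxy]dimethylsilane | COC(=C(C)C)O[Si](C)(C)C(C)(C)C | intermediate
22 | C8 tert-butyldimethylsilyl enol ether (C8=C9, ring-cis) with C(CH3)2CO2CH3 on C1 (1S,4S,5R,1′S) | C1C[C@@H]2[C@@H](c3ccccc3)c3c(OC)cc(OC)cc3O[C@@]2(C)CC[C@H](C(C)(C)C(=O)OC)/C=C\1O[Si](C)(C)C(C)(C)C | intermediate
23 | corresponding neopentyl alcohol, C(CH3)2CH2OH on C1 | C1C[C@@H]2[C@@H](c3ccccc3)c3c(OC)cc(OC)cc3O[C@@]2(C)CC[C@H](C(C)(C)CO)/C=C\1O[Si](C)(C)C(C)(C)C | intermediate
24 | corresponding neopentyl p-toluenesulfonate | C1C[C@@H]2[C@@H](c3ccccc3)c3c(OC)cc(OC)cc3O[C@@]2(C)CC[C@H](C(C)(C)COS(=O)(=O)c3ccc(C)cc3)/C=C\1O[Si](C)(C)C(C)(C)C | intermediate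
25 | tris(dimethylamino)sulfonium C8=C9 enolate of the keto sulfonate | C1C[C@@H]2[C@@H](c3ccccc3)c3c(OC)cc(OC)cc3O[C@@]2(C)CC[C@H](C(C)(C)COS(=O)(=O)c3ccc(C)cc3)/C=C\1[O-].CN(C)[S+](N(C)C)N(C)C | intermediate (not isolated)
26 | cis-fused cyclobutane ketone, C9 epimer of 27 (1S,4S,5R,9S,1′S) | O=C1CC[C@@H]2[C@@H](c3ccccc3)c3c(OC)cc(OC)cc3O[C@@]2(C)CC[C@H]2[C@@H]1CC2(C)C | intermediate (not isolated)
27 | trans-fused cyclobutane ketone, 5,7-dimethoxy (1S,4S,5R,9R,1′S) | O=C1CC[C@@H]2[C@@H](c3ccccc3)c3c(OC)cc(OC)cc3O[C@@]2(C)CC[C@H]2[C@H]1CC2(C)C | intermediate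
28 | trans-fused cyclobutane ketone, 5,7-dihydroxy | O=C1CC[C@@H]2[C@@H](c3ccccc3)c3c(O)cc(O)cc3O[C@@]2(C)CC[C@H]2[C@H]1CC2(C)C | intermediate
29 | 5,7-dihydroxy compound with exocyclic C8 methylene | C=C1CC[C@@H]2[C@@H](c3ccccc3)c3c(O)cc(O)cc3O[C@@]2(C)CC[C@H]2[C@H]1CC2(C)C | intermediate
30 | 6,8-bis(dimethyliminiomethyl) dichloride of 29 | C=C1CC[C@@H]2[C@@H](c3ccccc3)c3c(O)c(C=[N+](C)C)c(O)c(C=[N+](C)C)c3O[C@@]2(C)CC[C@H]2[C@H]1CC2(C)C.[Cl-].[Cl-] | intermediate (not isolated)
31 | CNP0253700.1, 6,8-diformyl-5,7-dihydroxy compound (1S,4S,5R,9R,1′S) | C=C1CC[C@@H]2[C@@H](c3ccccc3)c3c(O)c(C=O)c(O)c(C=O)c3O[C@@]2(C)CC[C@H]2[C@H]1CC2(C)C | target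

## Step count and least certain steps

Total step count: 21 (19 in the main line, plus the preparations of 5 and 21). Longest linear sequence: 19 steps from 1 (steps 1, 3–13 and 15–21).

**Step 13 (key step).** The ground-state half-chair of 18 places the two chains trans-diaxial and far apart, so intermolecular metathesis to dimers and oligomers may outrun closure, and turnover at the electron-poor vinyl ketone may be slow. Fallback: close ring C at C8–C9 by a chromium-mediated addition instead. It sets out from aldehyde 13. Stork–Zhao olefination (Ph3PCH2I iodide, NaN(SiMe3)2, THF/DMPU, −78 °C) should give the (Z)-vinyl iodide F1. Bu4NF then gives the alcohol F2, and Dess–Martin oxidation the iodo aldehyde F3. Nozaki–Hiyama–Kishi cyclisation (CrCl2 with catalytic NiCl2, DMF/THF, high dilution; divalent chromium) should form the nine-membered (Z)-allylic alcohol F4. Dess–Martin oxidation of F4 returns to the route at 19. This path is one operation shorter than steps 8–13 but uses excess chromium salt.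

**Step 15.** The ketene acetal may attack the other face of the flexible nine-membered enone, giving poor or reversed selectivity at C1. Fallback, setting out from 19: if step 15 delivers mainly the C1-epimeric silyl enol ether F5, Saegusa–Ito oxidation (Pd(OAc)2, MeCN; divalent palladium) converts it into the β-substituted enone F6 with the C9=C1 bond restored. Conjugate reduction with [(Ph3P)CuH]6 in the presence of t-BuMe2SiCl then delivers hydride to the face the carbon nucleophile had used, which inverts C1 and returns to the route at 22.

**Step 5.** The pseudoaxial phenyl group lies on the face the allylsilane must use, so attack syn to the C3 chain may compete and give the C2 epimer. Fallback, from lactone 7: reverse the order of the two C2 substituents. Addition of but-3-enylmagnesium bromide (from 4-bromobut-1-ene and Mg, THF, −40 °C) gives the butenyl hemiketal F7. Al(CH3)3 in CH2Cl2 then delivers methyl to the face that allyl had taken, which returns to the route at 14 and saves steps 6–8.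

**Step 18.** Substitution at the neopentyl carbon is slow, so proton exchange may move the enolate to C7 (six-membered ring closure) or simply return the open ketone. Fallback, from enone 19: [2+2] photocycloaddition with isobutylene (Pyrex-filtered light, CH2Cl2, −78 °C), which is known to place the gem-dimethyl carbon on the β-carbon of cyclic enones, followed by the same KOt-Bu equilibration; it returns at 27. Its own risks are Z/E isomerisation of the medium-ring enone and the same facial question at C1.

**Step 19.** BBr3 may ionise the tertiary C4–O bond, opening the chroman or scrambling C4. Fallback, from ketone 27: carry out the Wittig methylenation first (as in step 20) to give the dimethoxy alkene F8, then cleave both methyl ethers nucleophilically with CH3MgI at about 160 °C without solvent, a method that tolerates alkenes; it returns at 29.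

## Further compounds

F1 | step 13 | (Z)-vinyl iodide, 2-[(Z)-4-iodobut-3-enyl] analogue of 14 | CC(C)(C)[Si](c1ccccc1)(c1ccccc1)OCCC[C@@H]2[C@@H](c3ccccc3)c3c(OC)cc(OC)cc3O[C@@]2(C)CC/C=C\I
F2 | step 13 | desilylated alcohol of F1 | OCCC[C@@H]2[C@@H](c3ccccc3)c3c(OC)cc(OC)cc3O[C@@]2(C)CC/C=C\I
F3 | step 13 | iodo aldehyde from F2 | O=CCC[C@@H]2[C@@H](c3ccccc3)c3c(OC)cc(OC)cc3O[C@@]2(C)CC/C=C\I
F4 | step 13 | chroman-fused (Z)-cyclonon-2-enol, C8 carbinol epimers | OC1CC[C@@H]2[C@@H](c3ccccc3)c3c(OC)cc(OC)cc3O[C@@]2(C)CC/C=C\1
F5 | step 15 | C1 epimer of 22 | C1C[C@@H]2[C@@H](c3ccccc3)c3c(OC)cc(OC)cc3O[C@@]2(C)CC[C@@H](C(C)(C)C(=O)OC)/C=C\1O[Si](C)(C)C(C)(C)C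
F6 | step 15 | ring-cis cyclonon-2-enone with C(CH3)2CO2CH3 on C1 | O=C1CC[C@@H]2[C@@H](c3ccccc3)c3c(OC)cc(OC)cc3O[C@@]2(C)CC/C(C(C)(C)C(=O)OC)=C\1
F7 | step 5 | (3R,4S)-2-(but-3-enyl)-3-[3-(tert-butyldiphenylsilyloxy)propyl]-5,7-dimethoxy-4-phenylchroman-2-ol (C2 epimers) | CC(C)(C)[Si](c1ccccc1)(c1ccccc1)OCCC[C@@H]1[C@@H](c2ccccc2)c2c(OC)cc(OC)cc2OC1(O)CCC=C
F0 | step 18 | none | none
F8 | step 19 | 5,7-dimethoxy compound with exocyclic C8 methylene (1S,4S,5R,9R,1′S) | C=C1CC[C@@H]2[C@@H](c3ccccc3)c3c(OC)cc(OC)cc3O[C@@]2(C)CC[C@H]2[C@H]1CC2(C)C
A1 | alternative 1 | chroman-linked 2-diazo-4,4-dimethyl-3-alkylcyclopentanone | CC(C)(C)[Si](C)(C)OCC[C@@H]2[C@@H](c3ccccc3)c3c(OC)cc(OC)cc3O[C@@]2(C)CC[C@H]2C(=[N+]=[N-])C(=O)CC2(C)C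
A2 | alternative 1 | chroman-linked methyl trans-3,3-dimethyl-2-alkylcyclobutanecarboxylate | CC(C)(C)[Si](C)(C)OCC[C@@H]2[C@@H](c3ccccc3)c3c(OC)cc(OC)cc3O[C@@]2(C)CC[C@H]2[C@H](C(=O)OC)CC2(C)C
A3 | alternative 2 | cis-2-vinyl-3-alkenyl-6,6-dimethylbicyclo[3.2.0]heptan-2-ol with the (E)-diarylmethyl-substituted alkenyl group | C=C[C@@]1(O)[C@@H](/C(C)=C/[C@@H](c2ccccc2)c2c(OC)cc(OC)cc2O)C[C@H]2[C@@H]1CC2(C)C
A4 | alternative 2 | trans-cyclobutane-fused (Z)-cyclonon-5-enone with the diarylmethyl group on C5 | O=C1CC[C@H]([C@@H](c2ccccc2)c2c(OC)cc(OC)cc2O)/C(C)=C\C[C@H]2[C@H]1CC2(C)C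
A5 | alternative 3 | ten-membered cyclic sulfone (sulfur between C2 and C3) with the C8 ethylene ketal | O1CCOC12CC[C@@H]3[C@@H](c4ccccc4)c4c(OC)cc(OC)cc4O[C@@]3(C)CS(=O)(=O)C[C@H]3[C@H]2CC3(C)C
A6 | alternative 3 | nine-membered (Z)-C2=C3 cycloalkene with the C8 ethylene ketal | O1CCOC12CC[C@@H]3[C@@H](c4ccccc4)c4c(OC)cc(OC)cc4O[C@@]3(C)/C=C\[C@H]3[C@H]2CC3(C)C
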